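**Retrosynthetic overview** (ring locants: O1, C2 bearing the side chain, C3 bearing CO2H, C4 bearing CH3, C5 the lactone C=O; side-chain carbons C1′ on C2 to C15′, the methyl)
- Target 16 ⇐ tert-butyl ester 15 ⇐ side-chain bond C6′–C7′: primary bromide 12 (lactone ring plus C1′–C6′) + 1-methylcyclooctan-1-ol 14 (C7′–C15′).
- Enabling feature: ketone carbon C14′ and C7′ are 1,8-related, so C7′–C14′ are the eight ring carbons of 14, C15′ its methyl and the ketone oxygen its hydroxyl. β-Scission of the temporary ring bond C14′–C7′ unveils the methyl ketone and places a radical on C7′.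
- 12 ⇐ C4 methylation trans to the C3 ester ⇐ lactone 10 ⇐ ozonolysis and lactol oxidation of anti allyl hydroxy ester 7 ⇐ Fráter–Seebach allylation (sets C3) of 5 ⇐ Noyori hydrogenation (sets C2) of β-keto ester 4 ⇐ acetoacetate dianion + 1,5-dibromopentane.
- Ring order: the cyclooctane is bought as cyclooctanone; the lactone, the only ring of the target, is closed in step 4; the cyclooctane is opened in step 7.

Key step: step 7

**Step 1**
Reactants: 1 tert-butyl 3-oxobutanoate; 2 1,5-dibromopentane
Product: 4 tert-butyl 9-bromo-3-oxononanoate, via acetoacetate dianion 3 (not isolated)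
Conditions: NaH, THF, 0 °C; n-BuLi, 0 °C; 2 (3 equiv), 0 °C → rt; 1 M HCl
Reagents that add atoms: none
Why: Huckin–Weiler dianion alkylation, in which the terminal carbanion of the dianion is far more nucleophilic than the central enolate and displaces one bromide of the excess dibromide; no stereocentre is formed.

**Step 2**
Reactants: 4 tert-butyl 9-bromo-3-oxononanoate
Product: 5 tert-butyl (3S)-9-bromo-3-hydroxynonanoate
Conditions: H2 (50 atm), RuCl2[(S)-BINAP] (0.5 mol %), MeOH, 50 °C
Reagents that add atoms: none
Why: Noyori asymmetric hydrogenation of a β-keto ester, in which the ester-chelated (S)-BINAP–Ru hydride reduces one ketone face and should set C3 as S (the later ring C2), the primary bromide and the tert-butyl ester being inert to the catalyst.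

**Step 3**
Reactants: 5 tert-butyl (3S)-9-bromo-3-hydroxynonanoate
Product: 7 tert-butyl (2S,3S)-9-bromo-3-hydroxy-2-(prop-2-en-1-yl)nonanoate, via dilithium alkoxide enolate 6 (not isolated)
Conditions: LDA (2.2 equiv), THF, −78 → −40 °C; allyl bromide (2 equiv), DMPU, −78 → −30 °C; 1 M HCl, 0 °C
Reagents that add atoms: allyl bromide, C=CCBr
Why: Fráter–Seebach alkylation, in which the six-membered lithium chelate of the alkoxide enolate is allylated on the face anti to the C3 chain, which should set C2 as S (2,3-anti, the later ring C3), while the unactivated primary bromide is a much poorer electrophile than allyl bromide at these temperatures.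

**Step 4**
Reactants: 7 tert-butyl (2S,3S)-9-bromo-3-hydroxy-2-(prop-2-en-1-yl)nonanoate
Product: 10 tert-butyl (2S,3S)-2-(6-bromohexyl)-5-oxooxolane-3-carboxylate, via ozonide 8 (not isolated), via lactol 9 (not isolated)
Conditions: O3, CH2Cl2, −78 °C; Me2S, −78 °C → rt; evaporate; TEMPO (10 mol %), PhI(OAc)2 (1.3 equiv), CH2Cl2, rt
Reagents that add atoms: ozone, [O-][O+]=O
Why: Ozonolysis with reductive work-up turns the allyl group into a γ-hydroxy aldehyde that closes by 5-exo-trig addition to the lactol, and TEMPO/PhI(OAc)2 lactol oxidation gives the γ-lactone with both stereocentres untouched, so the anti diad of 7 becomes the 2,3-cis ring.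

**Step 5**
Reactants: 10 tert-butyl (2S,3S)-2-(6-bromohexyl)-5-oxooxolane-3-carboxylate
Product: 12 tert-butyl (2S,3S,4S)-2-(6-bromohexyl)-4-methyl-5-oxooxolane-3-carboxylate, via lithium lactone enolate 11 (not isolated)
Conditions: LiHMDS (1.05 equiv), THF, −78 °C; MeI (3 equiv), −78 → −50 °C; aq NH4Cl
Reagents that add atoms: iodomethane, CI
Why: Lactone enolate alkylation, in which kinetic deprotonation at the unhindered and more acidic lactone α-CH2 is followed by methylation on the ring face opposite to the C3 ester and the C2 chain, which should set C4 as S, trans to the ester.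

**Step 6**
Reactants: 13 cyclooctanone
Product: 14 1-methylcyclooctan-1-ol
Conditions: MeMgBr (1.3 equiv), THF, 0 °C → rt; 1 M HCl, 0 °C
Reagents that add atoms: methylmagnesium bromide, C[Mg]Br
Why: Grignard 1,2-addition to the ketone gives the tertiary carbinol, which carries C7′–C15′ of the side chain with the future ketone oxygen already in place.

**Step 7**
Reactants: 12 tert-butyl (2S,3S,4S)-2-(6-bromohexyl)-4-methyl-5-oxooxolane-3-carboxylate; 14 1-methylcyclooctan-1-ol (2.5 equiv)
Product: 15 tert-butyl (2S,3S,4S)-4-methyl-5-oxo-2-(14-oxopentadecyl)oxolane-3-carboxylate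
Conditions: CeCl3 (10 mol %), n-Bu4NCl (30 mol %), 9,10-diphenylanthracene (5 mol %), NiBr2·dme (10 mol %), 4,4′-di-tert-butyl-2,2′-bipyridine (12 mol %), NaHCO3 (1.5 equiv), MeCN, 400 nm LEDs, 25 °C, Ar
Reagents that add atoms: none
Why: Proposed new method: LMCT photolysis of the Ce(IV) alkoxide of 14 should give the tertiary alkoxy radical, whose β-scission of the ring bond C14′–C7′ unveils the methyl ketone and an 8-oxononyl primary radical; this radical is captured by the alkylnickel(II) formed from bromide 12, and reductive elimination from Ni(III) makes the C6′–C7′ bond. Photoexcited diphenylanthracene should return Ni(I) to Ni(0) and its radical cation re-oxidise Ce(III), so the coupling is redox neutral and only HBr is lost. The closest known reaction types are the cerium-photocatalysed ring-opening functionalisation of unstrained cycloalkanols, its cerium/nickel dual-catalytic arylation variant, and the nickel/photoredox decarboxylative C(sp3)–C(sp3) coupling of alkyl radicals with primary alkyl bromides. No ring is closed (the temporary cyclooctane is opened) and no stereocentre is formed; the three lactone stereocentres are spectators under these near-neutral room-temperature conditions. The step needs β-scission of the ring bond to beat transannular 1,5-hydrogen abstraction and loss of methyl, which the tertiary carbinol (ketone formation), the release of cyclooctane strain and the formation of a primary rather than a methyl radical should secure. It also needs cross-coupling to beat dimerisation and reduction of the radical, which the excess of inexpensive 14 and the ready oxidative addition of the primary bromide to nickel should favour.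

**Step 8**
Reactants: 15 tert-butyl (2S,3S,4S)-4-methyl-5-oxo-2-(14-oxopentadecyl)oxolane-3-carboxylate
Product: 16 (2S,3S,4S)-4-methyl-5-oxo-2-(14-oxopentadecyl)oxolane-3-carboxylic acid
Conditions: TFA/CH2Cl2 (1:3), 0 °C → rt
Reagents that add atoms: none
Why: Acidolysis of the tert-butyl ester (E1 loss of isobutene) frees the carboxylic acid without base, so the 2,3-cis relationship, the lactone and the methyl ketone should be preserved.

**Compound list**
1 | tert-butyl 3-oxobutanoate | CC(=O)CC(=O)OC(C)(C)C | starting material
2 | 1,5-dibromopentane | BrCCCCCBr | starting material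
3 | sodium lithium dianion of 1 | [Na+].[Li+].C=C([O-])C=C([O-])OC(C)(C)C | intermediate
4 | tert-butyl 9-bromo-3-oxononanoate | BrCCCCCCC(=O)CC(=O)OC(C)(C)C | intermediate
5 | tert-butyl (3S)-9-bromo-3-hydroxynonanoate | BrCCCCCC[C@H](O)CC(=O)OC(C)(C)C | intermediate
6 | dilithium alkoxide enolate of 5 | [Li+].[Li+].BrCCCCCC[C@H]([O-])C=C([O-])OC(C)(C)C | intermediate
7 | tert-butyl (2S,3S)-9-bromo-3-hydroxy-2-(prop-2-en-1-yl)nonanoate | BrCCCCCC[C@H](O)[C@H](CC=C)C(=O)OC(C)(C)C | intermediate
8 | tert-butyl (2S,3S)-9-bromo-3-hydroxy-2-(1,2,4-trioxolan-3-ylmethyl)nonanoate (ozonide) | BrCCCCCC[C@H](O)[C@H](CC1OCOO1)C(=O)OC(C)(C)C | intermediate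
9 | tert-butyl (2S,3S)-2-(6-bromohexyl)-5-hydroxyoxolane-3-carboxylate (lactol, both C5 epimers) | BrCCCCCC[C@@H]1OC(O)C[C@@H]1C(=O)OC(C)(C)C | intermediate
10 | tert-butyl (2S,3S)-2-(6-bromohexyl)-5-oxooxolane-3-carboxylate (side chain and ester cis) | BrCCCCCC[C@@H]1OC(=O)C[C@@H]1C(=O)OC(C)(C)C | intermediate
11 | lithium enolate of 10 | [Li+].BrCCCCCC[C@@H]1OC([O-])=C[C@@H]1C(=O)OC(C)(C)C | intermediate
12 | tert-butyl (2S,3S,4S)-2-(6-bromohexyl)-4-methyl-5-oxooxolane-3-carboxylate (2,3-cis, 3,4-trans) | BrCCCCCC[C@@H]1OC(=O)[C@@H](C)[C@@H]1C(=O)OC(C)(C)C | intermediate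
13 | cyclooctanone | O=C1CCCCCCC1 | starting material
14 | 1-methylcyclooctan-1-ol | CC1(O)CCCCCCC1 | intermediate
15 | tert-butyl (2S,3S,4S)-4-methyl-5-oxo-2-(14-oxopentadecyl)oxolane-3-carboxylate | CC(=O)CCCCCCCCCCCCC[C@@H]1OC(=O)[C@@H](C)[C@@H]1C(=O)OC(C)(C)C | intermediate
16 | (2S,3S,4S)-4-methyl-5-oxo-2-(14-oxopentadecyl)oxolane-3-carboxylic acid | CC(=O)CCCCCCCCCCCCC[C@@H]1OC(=O)[C@@H](C)[C@@H]1C(=O)O | target

**Step count**
Total: 8 steps. Longest linear sequence: 7 steps (steps 1–5, 7, 8).

**Steps most likely to fail**

1. Step 7. The cyclooctyloxy radical may undergo transannular 1,5-hydrogen abstraction instead of β-scission. The primary radical may also be intercepted too slowly by alkylnickel, so that it dimerises or is reduced, or the cerium and nickel cycles may quench each other. The fallback uses known chemistry, sets out from 12 and returns at 15. Purchased dec-9-enoic acid is oxidised under Tsuji–Wacker conditions (PdCl2 cat., CuCl, O2, DMF/H2O) to 9-oxodecanoic acid F1. F1 and 12 are then joined by the established nickel/photoredox decarboxylative C(sp3)–C(sp3) coupling of a carboxylic acid with a primary alkyl bromide (NiCl2·dme, 4,4′-dimethoxy-2,2′-bipyridine, Ir[dF(CF3)ppy]2(dtbbpy)PF6, K2CO3, MeCN/H2O, blue LEDs). This generates the same 8-oxononyl radical by loss of CO2, without an alkoxy radical or cerium, and should give 15.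

2. Step 5. Deprotonation may occur at C3 (α to the tert-butyl ester), followed by β-elimination of the ring carboxylate; a second methylation or poor facial selectivity is also possible. The fallback sets out from 10 and returns at 12. The ester is cleaved (TFA/CH2Cl2) to (2S,3S)-2-(6-bromohexyl)-5-oxooxolane-3-carboxylic acid F2. NaHMDS (2.2 equiv, THF, −78 °C) converts it into the disodium carboxylate enolate F3, in which the carboxylate blocks deprotonation at C3. Methylation with MeI trans to the carboxylate should give (2S,3S,4S)-2-(6-bromohexyl)-4-methyl-5-oxooxolane-3-carboxylic acid F4. Re-esterification with tert-butyl 2,2,2-trichloroacetimidate (CH2Cl2/cyclohexane, rt) leads back to 12.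

3. Step 3. LDA or the dianion may attack the primary bromide (elimination or intermolecular alkylation), and allylation may be incomplete or less anti-selective than expected. The fallback sets out from 4 and returns at 7, and avoids any strong base. Keto ester 4 is C-allylated (K2CO3, allyl bromide, acetone) to racemic tert-butyl 9-bromo-3-oxo-2-(prop-2-en-1-yl)nonanoate F5. F5 is then reduced by ketoreductase-catalysed dynamic kinetic resolution, using an enzyme selected from a commercial panel for the anti-(2S,3S) product (NADP+, glucose/glucose dehydrogenase, pH 7 buffer/DMSO, 30 °C). The α-stereocentre racemises under these conditions while one enantiomer is reduced, which sets both centres of 7 together.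

**Further compounds**
F1 | step 7 | 9-oxodecanoic acid | CC(=O)CCCCCCCC(=O)O
F2 | step 5 | (2S,3S)-2-(6-bromohexyl)-5-oxooxolane-3-carboxylic acid | BrCCCCCC[C@@H]1OC(=O)C[C@@H]1C(=O)O
F3 | step 5 | disodium carboxylate enolate of F2 | [Na+].[Na+].BrCCCCCC[C@@H]1OC([O-])=C[C@@H]1C(=O)[O-]
F4 | step 5 | (2S,3S,4S)-2-(6-bromohexyl)-4-methyl-5-oxooxolane-3-carboxylic acid | BrCCCCCC[C@@H]1OC(=O)[C@@H](C)[C@@H]1C(=O)O
F5 | step 3 | tert-butyl 9-bromo-3-oxo-2-(prop-2-en-1-yl)nonanoate (racemic) | BrCCCCCCC(=O)C(CC=C)C(=O)OC(C)(C)C
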